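Decide first to follow the share of Ez that reaches Ty, not Ty itself.

| flask | Ez | Ry | remark | time |
|---|---|---|---|---|
| north-west | 0.050 M | 0.075 M | run made earlier |  |
| east | 0.050 M | 0.037 M | run made earlier |  |
| grey | 0.050 M | 0.0750 M (fed, over 6.0 h) | all else is in the flask from the start; the feed brings no volume worth counting | 10 h |
| teal | 0.050 M (fed, over 6.0 h) | 0.0750 M | all else is in the flask from the start; the feed brings no volume worth counting | 10 h |
| blue | 0.050 M | 0.0750 M | everything together at the start | 10 h |

| north-west: time / h | north-west: Ty / % | east: time / min | east: Ty / % |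
|---|---|---|---|
| 0.500 | 3.8 | 6.00 | 0.4 |
| 1.50 | 8.3 | 20.0 | 1.4 |
| 3.00 | 10.9 | 30.0 | 1.9 |
| 4.00 | 11.8 | 50.0 | 3.4 |
| 6.00 | 13.2 | 80.0 | 3.8 |
| 8.00 | 13.8 | 90.0 | 4.5 |
| 10.0 | 13.1 | 120 | 4.9 |

(each reading ± 0.3 percentage points)

- which flask leads in amount of Ty, in percent of the Ez charged ("all alike" within 1.5 percentage points) (grey / teal / blue / all alike)
- how much Ty is there at the end, in percent of the Ez charged: grey
- how much Ty is there at the end, in percent of the Ez charged: teal
- how much Ty is there at the end, in percent of the Ez charged: blue

- a reading or a percentage of Ty counts all its forms, free or not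

Start with the main step alone, Ez + Ry → Ty. The first north-west reading gives k = 1.01 M⁻¹ h⁻¹, so a = k[Ry] = 0.0760 h⁻¹. The east run rises at 0.0420 h⁻¹ with 0.493 of that Ry, so within these readings the rate goes roughly with [Ry]. The Ty read in north-west accounts for 8.73% of its Ry, so freeze [Ry] and treat the step as pseudo-first-order. Blue would then hold a fraction m = 53.2% at 10 h, but the north-west run, the same recipe, read 13.1% there, which is less.

Now add one process. The runs do not prove it, but I take a loss of Ez second order in itself, a[Ez]²/c*. The share of Ez going to Ty at any moment is then 1/(1 + [Ez]/c*). Integrated over the charge, with m for the unfinished time, this gives roughly [Ty] = c* ln(m(1 + charge/c*)), and the north-west reading at 10.0 h yields c* = 2.88 mM, with the charge far above it. Call c* the crossover concentration, the [Ez] at which Ez goes equally to Ty and to its own loss.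

Then the feeds. In teal, freeze [Ez] as well: the feed balances both losses at about 16.4 mM, a share of 14.9%. With the tail after the feed, I reckon teal at 15.3%. In grey, Ez meets a rising [Ry] while it loses itself at 1.32 h⁻¹ from the start. That gives 4.17% of the Ez charged as Ty during the feed, and with the tail from a reckoned 5.61 mM of Ez, I reckon grey at 6.54%. So, taking blue at the north-west reading, I put teal above blue, and grey below it.

The forecast differs from this reckoning: it says all alike, with grey 13.3%, teal 13% and blue 13.5%, favouring an equilibrium under which “the order of addition doesn't matter”.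

The flasks give teal in the lead, with grey 7.30%, teal 16.1% and blue 13.1%.

    2 Ez → Vy (k = 7.70 M⁻¹ h⁻¹)
    Ez + Ry → Ty (k = 1.30 M⁻¹ h⁻¹)
    Aj ⇌ Ty, rate k3*(cs3 - [Ty]) while solid is left; crystals form when [Ty] > cs3 (solubility = 36.0 mM, k = 32.0 h⁻¹)
    Ty ⇌ Wy (K = 0.820, k = 0.0900 h⁻¹)
    Ez + Ry → Ji (k = 0.500 M⁻¹ h⁻¹)

Take a neighbour: teal again, but with 0.20 M of Ez over the same feed. Keeping c* at 2.88 mM, the steady [Ez] rises to 34.1 mM and the share falls to 7.79%. With the tail, the reckoning gives 8.49% of that charge as Ty. The neighbour flask holds 7.86% of its Ez as Ty at 10.0 h.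

(The readings stem from a simulated flask from invented constants; scatter was added.)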